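**Analysis of the target**

Compound 14 is a fully substituted oxolane (ring atoms O1, C2, C3, C4, C5). It carries a 4-hydroxyphenyl group at C2, a 2,4-dihydroxybenzoyl group at C3, a hydroxy(4-hydroxyphenyl)methyl branch at C4 and a 2,4-dihydroxyphenyl group at C5. The four ring carbons and the carbinol carbon are stereocentres and all five are R. On the ring the C2 aryl group is trans to the C3 aroyl group, while the C3 aroyl group, the C4 branch and the C5 aryl group share one face (2,3-trans, 3,4-cis, 4,5-cis). The molecule is fragile. C3 is α to the ketone and β to the ring oxygen, so base can epimerise it or open the ring by β-elimination across C2–O1. The two ring C–O bonds and the carbinol are benzylic and para or ortho to phenols, so acid, phenoxide formation or hydrogenolysis can break them. The six phenols must therefore be unmasked last under nearly neutral conditions. The difficulty lies in the contiguous cis triad C3/C4/C5, which is the crowded arrangement, and in setting five stereocentres in absolute terms with no existing one to build on. The plan rests on a hidden twofold symmetry: the ketone carbon and C5 carry the same 2,4-dihydroxyphenyl group, C2 and the carbinol carbon carry the same 4-hydroxyphenyl group, and C3 and C4 are the α-carbons of these two pairs. If C5 is raised to the ketone level and O1–C5 is opened, the result is a C2-symmetric 2,3-bis(α-hydroxybenzyl)-1,4-diketone, so 14 is that diketone with one of two equivalent hemiketals reduced.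

**Retrosynthetic reasoning**

The last operation is the release of the six phenols from the hexasilyl ether 13. Silyl ethers are cut at the O–Si bond by buffered fluoride, so no C–O bond of the oxolane or the carbinol is touched. They also tolerate enolisation, a Lewis acid and a hydride donor. No skeletal bond is cut here; this choice fixes the protecting group for the whole route.

In 13 the C5–H bond is taken back to a C5–OH bond, which puts C5 at the hemiketal level. The hydroxy ketone in the other half of 13 can close in the same way, so the precursor is the cis-fused bis-hemiketal 11, a ring tautomer of the open diketo diol 10. This cut is chosen because it turns an unsymmetrical target into a C2-symmetric precursor: the two hemiketals of 11 are homotopic, so reduction of either gives the same compound, 12, which opens to 13. The forward reaction must reduce only one hemiketal. It must also deliver hydride to the convex face of the bicyclic oxocarbenium ion, which places the C5 aryl group on the concave face, cis to the C4 branch. The 3,4-cis relationship is the ring fusion itself.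

Compound 10 holds two identical β-hydroxy ketone units that share the C3–C4 bond. Cutting C2–C3 and C4–carbinol carbon, both aldol bonds, gives the symmetric diketone 5 and two molecules of aldehyde 7. These bonds are chosen because each joins a pair of stereocentres that a closed aldol transition state controls, and because the fragments become very simple. The other symmetric cut, C3–C4, would leave the relative configuration of C3 and C4 to an uncontrolled coupling of two aldol units. The forward reaction has to give the syn relationship in each half, the same absolute sense in both halves (the C2 and not the meso isomer) and the R series. A chiral boron reagent on both enolate oxygens of 8 addresses all three. The isomer sought is also the only one that can fold into 11 with both 4-silyloxyphenyl groups exo, so an equilibrating aldol would reach the same relative configuration. Equilibration by retro-aldol would, however, erase the absolute configuration, and aryl β-hydroxy ketones dehydrate under base. The step is therefore planned under kinetic reagent control, and the stability of 11 is used only in the next step.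

The central CH2–CH2 bond of 5 joins two identical aryl methyl ketone units. Cutting it gives two molecules of ketone 3, which are joined through the enolate 4 by oxidation. Acylation routes to 5 are not compatible with the silyl ethers, and the coupling needs no second functionalised partner.

Ketone 3 and aldehyde 7 come from the phenols 1 and 6 by silylation with 2.

**Alternatives that were turned down**

Alternative 1: The disconnection removes the two aryl–carbon bonds at the hemiketal carbons of 11, then the C3–C4 bond and both lactone C–O bonds of the dilactone A2, which leads to two molecules of 4-hydroxycinnamic acid A1. In the forward key step A1 is oxidised at a graphite anode. Two phenoxyl radicals couple at the carbons next to the carboxyl groups, and each quinone methide is trapped by the carboxylate of the other half, which closes two cis-fused γ-lactones and gives A2.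
- For it: one step from a cheap acid without protecting groups, and the relative configuration at C3, C4 and both benzylic carbons is fixed because the rings close as the bonds form.
- Against it: a phenoxyl radical without ortho substituents also couples at ring carbons and at oxygen, so the wanted mode competes with others. A2 is formed racemic at an achiral electrode, so the single enantiomer needs a resolution that discards half. The two 2,4-dioxygenated aryl groups would have to be added to the lactone carbonyls as carbanions, where over-addition threatens and the phenols must first be protected.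
- Comparison: it is stronger in brevity to the bicyclic core and in the certainty of the relative configuration. The chosen route offers reagent control of the absolute configuration and has both aryl ketones in place from the start. Both share the mono-reduction of a symmetric bis-hemiketal.

Alternative 2: The disconnection cuts C2–C3 and O1–C2, so that 4-(allyloxy)benzaldehyde A4 is stitched into the γ-hydroxy ketone A3, which already holds C4, C5 and the carbinol carbon. In the forward key step Ba(OH)2 condenses A4 with the C3 methylene of A3, and the C5 hydroxyl adds to the β-carbon of the enone so formed to close the oxolane, giving A5.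
- For it: the unsymmetrical ring is built directly, so no statistical mono-reduction is needed. The allyl ethers come off with zerovalent palladium (Pd(PPh3)4) under neutral conditions, and the C2 aryl group enters late.
- Against it: A3 needs its own asymmetric synthesis of three contiguous stereocentres, which makes the linear sequence much longer. The ring closure is a 5-endo-trig oxa-Michael addition. C2 and C3 are set under equilibrating base, where the isomer with the C3 aroyl group trans to both neighbours should be favoured over the 3,4-cis arrangement of 14.
- Comparison: it is stronger in avoiding a desymmetrisation. The chosen route fixes the 3,4-cis relationship as a ring fusion, not as an equilibrium, and reaches the target in six steps.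

Alternative 3: The disconnection cuts C3–ketone carbon and C4–carbinol carbon as the two bonds of a [2+2] photocycloaddition between the butenolide A6 and the aryl ketene acetal A7. In the forward key step excited A6 adds A7 across its double bond on the face opposite its aryl group and gives the cis-fused cyclobutane ketal lactone A8. Ketal hydrolysis and Baeyer–Villiger oxygen insertion at the benzylic cyclobutane carbon would then give a second γ-lactone of the same bicyclic type as A2.
- For it: one stereocentre of A6 controls the rest. The two carbonyl-derived carbons of A8 are different (ketal and lactone), so the two 2,4-dioxygenated aryl groups could be added one at a time and no statistical mono-reduction arises. This is a real advantage over the chosen route.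
- Against it: A6 must be made enantiopure. The photochemical step must keep head-to-tail regiochemistry with a styrene-type alkene that can also quench the excited enone. The peracid step works on electron-rich arenes. Two carbanion additions to carbonyl groups and a reduction still follow, so the sequence is about twice as long.
- Comparison: it is stronger in differentiating the two halves. The chosen route is much shorter, avoids photochemistry and aryl carbanions, and sets four stereocentres in one operation.

Key step: step 4

Assumption: the facial preference known for (Z)-enol diisopinocampheylborinates of α-methylene ketones is taken to hold for 5, so that (+)-Ipc2BOTf (all isopinocampheyl groups from (−)-α-pinene) sends each enolate carbon to the Re face of 7. If the sense is the reverse, the antipodal reagent is used and nothing else changes.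

Assumption: 10 is written as the open diketo diol although it may rest partly or wholly as hemiketals. The hemiketal carbons of 11 and 12 are anomeric and are left unassigned.

**Steps**

Step 1
Reactants: 1 2',4'-dihydroxyacetophenone; 2 tert-butyldimethylsilyl chloride
Product: 3 1-[2,4-bis(tert-butyldimethylsilyloxy)phenyl]ethan-1-one
Conditions: TBSCl (2.6 equiv), imidazole (5 equiv), DMAP (cat.), DMF, rt → 45 °C
Reagents that add atoms: tert-butyldimethylsilyl chloride (2), CC(C)(C)[Si](C)(C)Cl
Why: Imidazole-promoted silyl ether formation; the 4-OH reacts at once and the hydrogen-bonded 2-OH more slowly, hence the excess reagent, the nucleophilic catalyst and gentle warming. No stereocentre is involved.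

Step 2
Reactants: 3 1-[2,4-bis(tert-butyldimethylsilyloxy)phenyl]ethan-1-one (two molecules)
Product: 5 1,4-bis[2,4-bis(tert-butyldimethylsilyloxy)phenyl]butane-1,4-dione, via lithium enolate 4 (not isolated)
Conditions: LiN(i-Pr)2 (1.05 equiv), THF, −78 °C; CuCl2 (1.1 equiv), DMF, −78 °C → rt
Reagents that add atoms: none
Why: Oxidative homocoupling of a ketone enolate: CuCl2 oxidises the lithium enolate 4 and two α-carbons join to the symmetric 1,4-diketone. Ketone 3 has a single enolisable position and no stereocentre is formed; low temperature and a short enolate lifetime keep the ortho silyl group on the phenol oxygen.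

Step 3
Reactants: 6 4-hydroxybenzaldehyde; 2 tert-butyldimethylsilyl chloride
Product: 7 4-(tert-butyldimethylsilyloxy)benzaldehyde
Conditions: TBSCl (1.2 equiv), imidazole (2 equiv), CH2Cl2, rt
Reagents that add atoms: tert-butyldimethylsilyl chloride (2), CC(C)(C)[Si](C)(C)Cl
Why: Silyl ether formation on an unhindered phenol; the aldehyde is inert to the reagents.

Step 4
Reactants: 5 1,4-bis[2,4-bis(tert-butyldimethylsilyloxy)phenyl]butane-1,4-dione; 7 4-(tert-butyldimethylsilyloxy)benzaldehyde (two molecules)
Product: 10 (2R,3R)-1,4-bis[2,4-bis(tert-butyldimethylsilyloxy)phenyl]-2,3-bis{(R)-[4-(tert-butyldimethylsilyloxy)phenyl](hydroxy)methyl}butane-1,4-dione, via bis(enol borinate) 8 (not isolated), via bis(boron aldolate) 9 (not isolated)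
Conditions: (+)-Ipc2BOTf (2.6 equiv; from (+)-Ipc2BH and TfOH, hexane, rt), i-Pr2NEt (3.5 equiv), CH2Cl2, −78 → 0 °C; 7 (2.6 equiv), −78 → −20 °C; MeOH, pH 7 buffer, 30% H2O2, 0 °C
Reagents that add atoms: none
Why: Proposed new method: twofold soft enolisation of 5 with the chiral boron triflate and a tertiary amine should give the (1Z,3Z)-bis(enol borinate) 8, since aryl alkyl ketones enolise with the aryl group trans to the chain, and each enolate carbon then adds to 7 through a closed six-membered chair transition state with boron bound to both oxygens, forming C2–C3 and C4–carbinol carbon; the closest known reaction types are the syn-selective aldol of (Z)-enol diisopinocampheylborinates of single α-methylene ketones and the twofold aldol of succinate dienolates with aryl aldehydes that leads to 2,6-diaryl dilactones. No ring is closed in the bond-forming events; the two five-membered hemiketal rings can form only afterwards, each by 5-exo-trig addition of a carbinol hydroxyl to the distal ketone, and are used in step 5. The two carbinol carbons (both R) are set by the isopinocampheyl ligands, which decide that the Re face of the aldehyde enters the chair. C3 and C4 (both R) follow from the Z enolate geometry, which puts the aryl group of 7 equatorial in the chair and gives the syn relationship within each half. Both boron atoms carry ligands of the same hand, so the two additions have the same sense, which is what the C2-symmetric and not the meso adduct requires. One wrong addition gives the meso-type diastereomer and not the enantiomer, so the ligand preference acts twice on the enantiomeric purity of 10 and the errors can be removed by chromatography. The selectivity the step needs is face control in the second addition against whatever bias the two stereocentres just made exert, and only the ligands secure it, which is the open point. The aldolates stay as boron chelates at or below −20 °C and are freed by buffered oxidative work-up, so that neither retro-aldol nor dehydration to the enone can undo the result.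

Step 5
Reactants: 10 (2R,3R)-1,4-bis[2,4-bis(tert-butyldimethylsilyloxy)phenyl]-2,3-bis{(R)-[4-(tert-butyldimethylsilyloxy)phenyl](hydroxy)methyl}butane-1,4-dione
Product: 13 [(2R,3R,4R,5R)-5-[2,4-bis(tert-butyldimethylsilyloxy)phenyl]-2-[4-(tert-butyldimethylsilyloxy)phenyl]-4-{(R)-[4-(tert-butyldimethylsilyloxy)phenyl](hydroxy)methyl}oxolan-3-yl][2,4-bis(tert-butyldimethylsilyloxy)phenyl]methanone, via bis-hemiketal 11 (not isolated), via bicyclic mono-hemiketal 12 (not isolated)
Conditions: BF3·OEt2 (2 equiv), Et3SiH (1.0 equiv, slow addition), CH2Cl2, −78 °C; sat. NaHCO3, −78 °C; recovered 10 resubmitted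
Reagents that add atoms: none
Why: Ionic hydrogenation of a cyclic hemiketal (reductive etherification of a γ-hydroxy ketone): BF3 closes 10 to 11 and ionises one hemiketal to an aryl-stabilised five-membered oxocarbenium ion, which takes hydride from the silane on the convex face of the cis-fused bicycle, so the hydrogen at C5 is exo and the aryl group ends up cis to the C4 branch (C5 R). The two hemiketals are homotopic, so the first reduction gives one compound whichever reacts; limiting silane is meant to stop it there, and on work-up the untouched hemiketal of 12 opens to the hydroxy ketone 13.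

Step 6
Reactants: 13 hexakis(tert-butyldimethylsilyl) ether of 14
Product: 14 [(2R,3R,4R,5R)-5-(2,4-dihydroxyphenyl)-4-[(R)-hydroxy(4-hydroxyphenyl)methyl]-2-(4-hydroxyphenyl)oxolan-3-yl](2,4-dihydroxyphenyl)methanone (CNP0244141.1)
Conditions: Bu4NF (8 equiv), AcOH (8 equiv), THF, 0 °C → rt
Reagents that add atoms: none
Why: Fluoride cleavage of aryl silyl ethers, driven by the Si–F bond; acetic acid protonates each phenoxide as it forms, so that neither β-elimination across C2–O1 nor quinone-methide opening of the benzylic C–O bonds should scramble C2, C3 or C5. No stereocentre is touched.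

**Compound list**

1 | 2',4'-dihydroxyacetophenone | CC(=O)c1ccc(O)cc1O | starting material
2 | tert-butyldimethylsilyl chloride | CC(C)(C)[Si](C)(C)Cl | starting material
3 | 1-[2,4-bis(tert-butyldimethylsilyloxy)phenyl]ethan-1-one | CC(=O)c1ccc(O[Si](C)(C)C(C)(C)C)cc1O[Si](C)(C)C(C)(C)C | intermediate
4 | lithium enolate of 3 (not isolated) | [Li]OC(=C)c1ccc(O[Si](C)(C)C(C)(C)C)cc1O[Si](C)(C)C(C)(C)C | intermediate
5 | 1,4-bis[2,4-bis(tert-butyldimethylsilyloxy)phenyl]butane-1,4-dione | O=C(CCC(=O)c1ccc(O[Si](C)(C)C(C)(C)C)cc1O[Si](C)(C)C(C)(C)C)c1ccc(O[Si](C)(C)C(C)(C)C)cc1O[Si](C)(C)C(C)(C)C | intermediate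
6 | 4-hydroxybenzaldehyde | O=Cc1ccc(O)cc1 | starting material
7 | 4-(tert-butyldimethylsilyloxy)benzaldehyde | O=Cc1ccc(O[Si](C)(C)C(C)(C)C)cc1 | intermediate
8 | (1Z,3Z)-1,4-bis[2,4-bis(tert-butyldimethylsilyloxy)phenyl]buta-1,3-diene-1,4-diyl bis(diisopinocampheylborinate), isopinocampheyl groups from (−)-α-pinene (not isolated) | B([C@H]1C[C@H]2C[C@@H]([C@@H]1C)C2(C)C)([C@H]1C[C@H]2C[C@@H]([C@@H]1C)C2(C)C)O/C(=C\C=C(/OB([C@H]1C[C@H]2C[C@@H]([C@@H]1C)C2(C)C)[C@H]1C[C@H]2C[C@@H]([C@@H]1C)C2(C)C)c1ccc(O[Si](C)(C)C(C)(C)C)cc1O[Si](C)(C)C(C)(C)C)c1ccc(O[Si](C)(C)C(C)(C)C)cc1O[Si](C)(C)C(C)(C)C | intermediate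
9 | bis(diisopinocampheylboron) aldolate of 10, boron on both carbinol oxygens (not isolated) | O=C(c1ccc(O[Si](C)(C)C(C)(C)C)cc1O[Si](C)(C)C(C)(C)C)[C@@H]([C@@H](OB([C@H]1C[C@H]2C[C@@H]([C@@H]1C)C2(C)C)[C@H]1C[C@H]2C[C@@H]([C@@H]1C)C2(C)C)c1ccc(O[Si](C)(C)C(C)(C)C)cc1)[C@H]([C@@H](OB([C@H]1C[C@H]2C[C@@H]([C@@H]1C)C2(C)C)[C@H]1C[C@H]2C[C@@H]([C@@H]1C)C2(C)C)c1ccc(O[Si](C)(C)C(C)(C)C)cc1)C(=O)c1ccc(O[Si](C)(C)C(C)(C)C)cc1O[Si](C)(C)C(C)(C)C | intermediate
10 | (2R,3R)-1,4-bis[2,4-bis(tert-butyldimethylsilyloxy)phenyl]-2,3-bis{(R)-[4-(tert-butyldimethylsilyloxy)phenyl](hydroxy)methyl}butane-1,4-dione | O=C(c1ccc(O[Si](C)(C)C(C)(C)C)cc1O[Si](C)(C)C(C)(C)C)[C@@H]([C@@H](O)c1ccc(O[Si](C)(C)C(C)(C)C)cc1)[C@H]([C@@H](O)c1ccc(O[Si](C)(C)C(C)(C)C)cc1)C(=O)c1ccc(O[Si](C)(C)C(C)(C)C)cc1O[Si](C)(C)C(C)(C)C | intermediate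
11 | (1R,2R,5R,6R)-4,8-bis[2,4-bis(tert-butyldimethylsilyloxy)phenyl]-2,6-bis[4-(tert-butyldimethylsilyloxy)phenyl]-3,7-dioxabicyclo[3.3.0]octane-4,8-diol, cis-fused, both C2/C6 aryl groups exo, C4 and C8 unassigned (not isolated) | OC1(c2ccc(O[Si](C)(C)C(C)(C)C)cc2O[Si](C)(C)C(C)(C)C)O[C@@H](c2ccc(O[Si](C)(C)C(C)(C)C)cc2)[C@H]2[C@@H]1[C@H](c1ccc(O[Si](C)(C)C(C)(C)C)cc1)OC2(O)c1ccc(O[Si](C)(C)C(C)(C)C)cc1O[Si](C)(C)C(C)(C)C | intermediate
12 | 8-deoxy derivative of 11: cis-fused 3,7-dioxabicyclo[3.3.0]octan-4-ol with hydrogen exo and the aryl group endo at C8, C4 unassigned (not isolated) | OC1(c2ccc(O[Si](C)(C)C(C)(C)C)cc2O[Si](C)(C)C(C)(C)C)O[C@@H](c2ccc(O[Si](C)(C)C(C)(C)C)cc2)[C@H]2[C@@H]1[C@H](c1ccc(O[Si](C)(C)C(C)(C)C)cc1)O[C@H]2c1ccc(O[Si](C)(C)C(C)(C)C)cc1O[Si](C)(C)C(C)(C)C | intermediate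
13 | [(2R,3R,4R,5R)-5-[2,4-bis(tert-butyldimethylsilyloxy)phenyl]-2-[4-(tert-butyldimethylsilyloxy)phenyl]-4-{(R)-[4-(tert-butyldimethylsilyloxy)phenyl](hydroxy)methyl}oxolan-3-yl][2,4-bis(tert-butyldimethylsilyloxy)phenyl]methanone | O=C(c1ccc(O[Si](C)(C)C(C)(C)C)cc1O[Si](C)(C)C(C)(C)C)[C@@H]1[C@H]([C@@H](O)c2ccc(O[Si](C)(C)C(C)(C)C)cc2)[C@H](c2ccc(O[Si](C)(C)C(C)(C)C)cc2O[Si](C)(C)C(C)(C)C)O[C@H]1c1ccc(O[Si](C)(C)C(C)(C)C)cc1 | intermediate
14 | [(2R,3R,4R,5R)-5-(2,4-dihydroxyphenyl)-4-[(R)-hydroxy(4-hydroxyphenyl)methyl]-2-(4-hydroxyphenyl)oxolan-3-yl](2,4-dihydroxyphenyl)methanone | O=C(c1ccc(O)cc1O)[C@@H]1[C@H]([C@@H](O)c2ccc(O)cc2)[C@H](c2ccc(O)cc2O)O[C@H]1c1ccc(O)cc1 | target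

**Step count and risks**

Total step count: 6. Longest linear sequence: 5 steps (steps 1, 2, 4, 5, 6); step 3 is a one-step branch.

Step 4 (key step, proposed new method). Three things are most likely to go wrong. The second enolisation may stay incomplete, because the mono-enol borinate is hindered. The second addition may lose facial control if the two stereocentres just made oppose the ligands, which would divert material to the meso-type adduct. The ligand may also discriminate the aldehyde faces only weakly for an ortho-substituted aryl ketone.

The fallback uses known chemistry, sets out from 5 and returns at 10. It makes the two C–C bonds one after the other, each as an ordinary reagent-controlled syn aldol of a single (Z)-enol diisopinocampheylborinate. Diketone 5 is enolised on one side only (one equivalent of (+)-Ipc2BOTf and i-Pr2NEt) and added to one equivalent of 7, which should give the mono-aldol adduct F1, with unreacted 5 recovered. The carbinol is capped as the triethylsilyl ether F2 (Et3SiOTf, 2,6-lutidine, −78 °C) so that it cannot close onto the distal ketone. The remaining CH2–C=O unit of F2 is enolised and added to 7 in a second boron aldol to give the mono-triethylsilyl ether of 10 F3. AcOH–THF–H2O at room temperature removes the triethylsilyl group and gives 10. Each addition is then a separate operation with its own purification, and the capping group on F2 can be varied to change the bias the first half exerts on the second addition.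

Step 5. The most likely failure is over-reduction: the second hemiketal ionises by the same pathway, so limiting silane gives at best a statistical distribution. Ionisation and reduction at the benzylic carbinol positions para to silyloxy groups is also possible. Face selectivity could erode if the cation reacts from a ring-opened, monocyclic form.

The fallback sets out from 10 and returns at 14. It moves the statistical event from an irreversible reduction to a reversible protection. Monosilylation of 10 (t-BuMe2SiOTf, one equivalent, 2,6-lutidine, −78 °C) gives the mono-tert-butyldimethylsilyl ether of 10 F4; recovered 10 is resubmitted. In F4 only one hydroxyl can close onto a ketone, so excess Et3SiH/BF3·OEt2 at −78 °C can be used. Hydride adds anti to the C4 branch and should give the carbinol silyl ether of 13 F5. Removal of all seven silyl groups (HF·pyridine, THF/pyridine, 0 °C → rt) gives 14.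

Step 2. The most likely failures are transfer of the ortho silyl group from the phenol oxygen to the enolate oxygen through a six-membered transition state, and α-chlorination by CuCl2 in place of C–C coupling.

The fallback sets out from 3 and returns at 5. Soft enolisation with Me3SiOTf/Et3N (CH2Cl2, 0 °C) converts 3 into the trimethylsilyl enol ether F6 without a free metal enolate. Oxidative dimerisation of F6 with Ag2O in DMSO (about 65 °C) gives 5.

Step 6. The most likely failure is ring opening once phenoxides are present, by β-elimination across C2–O1 or through quinone methides, with loss of configuration at C2, C3 or C5. Slow cleavage at the hindered ortho positions would add to the exposure time.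

The fallback sets out from 13 and returns at 14. Fluoride cleavage is run in the presence of excess Ac2O (CsF, Ac2O, DMF, 0 °C), so that each phenoxide is acetylated as it is released. This should give the hexa-O-acetate of 14 F7 with the carbinol free, a neutral compound that can be purified. The phenolic acetates are then removed with NH4OAc in aqueous MeOH at room temperature, near neutrality, to give 14.

**Further compounds**

F1 | step 4 | (2R)-1,4-bis[2,4-bis(tert-butyldimethylsilyloxy)phenyl]-2-{(R)-[4-(tert-butyldimethylsilyloxy)phenyl](hydroxy)methyl}butane-1,4-dione (mono-aldol adduct) | O=C(c1ccc(O[Si](C)(C)C(C)(C)C)cc1O[Si](C)(C)C(C)(C)C)[C@@H]([C@@H](O)c1ccc(O[Si](C)(C)C(C)(C)C)cc1)CC(=O)c1ccc(O[Si](C)(C)C(C)(C)C)cc1O[Si](C)(C)C(C)(C)C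
F2 | step 4 | triethylsilyl ether of F1 | O=C(c1ccc(O[Si](C)(C)C(C)(C)C)cc1O[Si](C)(C)C(C)(C)C)[C@@H]([C@@H](O[Si](CC)(CC)CC)c1ccc(O[Si](C)(C)C(C)(C)C)cc1)CC(=O)c1ccc(O[Si](C)(C)C(C)(C)C)cc1O[Si](C)(C)C(C)(C)C
F3 | step 4 | mono-triethylsilyl ether of 10 | O=C(c1ccc(O[Si](C)(C)C(C)(C)C)cc1O[Si](C)(C)C(C)(C)C)[C@@H]([C@@H](O[Si](CC)(CC)CC)c1ccc(O[Si](C)(C)C(C)(C)C)cc1)[C@H]([C@@H](O)c1ccc(O[Si](C)(C)C(C)(C)C)cc1)C(=O)c1ccc(O[Si](C)(C)C(C)(C)C)cc1O[Si](C)(C)C(C)(C)C
F4 | step 5 | mono-tert-butyldimethylsilyl ether of 10 (one carbinol silylated) | O=C(c1ccc(O[Si](C)(C)C(C)(C)C)cc1O[Si](C)(C)C(C)(C)C)[C@@H]([C@@H](O[Si](C)(C)C(C)(C)C)c1ccc(O[Si](C)(C)C(C)(C)C)cc1)[C@H]([C@@H](O)c1ccc(O[Si](C)(C)C(C)(C)C)cc1)C(=O)c1ccc(O[Si](C)(C)C(C)(C)C)cc1O[Si](C)(C)C(C)(C)C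
F5 | step 5 | carbinol tert-butyldimethylsilyl ether of 13 (heptasilyl ether of 14) | O=C(c1ccc(O[Si](C)(C)C(C)(C)C)cc1O[Si](C)(C)C(C)(C)C)[C@@H]1[C@H]([C@@H](O[Si](C)(C)C(C)(C)C)c2ccc(O[Si](C)(C)C(C)(C)C)cc2)[C@H](c2ccc(O[Si](C)(C)C(C)(C)C)cc2O[Si](C)(C)C(C)(C)C)O[C@H]1c1ccc(O[Si](C)(C)C(C)(C)C)cc1
F6 | step 2 | {1-[2,4-bis(tert-butyldimethylsilyloxy)phenyl]ethenyloxy}trimethylsilane (trimethylsilyl enol ether of 3) | C=C(O[Si](C)(C)C)c1ccc(O[Si](C)(C)C(C)(C)C)cc1O[Si](C)(C)C(C)(C)C
F7 | step 6 | hexa-O-acetate of 14 (six phenolic acetates, carbinol free) | O=C(c1ccc(OC(C)=O)cc1OC(C)=O)[C@@H]1[C@H]([C@@H](O)c2ccc(OC(C)=O)cc2)[C@H](c2ccc(OC(C)=O)cc2OC(C)=O)O[C@H]1c1ccc(OC(C)=O)cc1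
A1 | alternative 1 | 4-hydroxycinnamic acid (p-coumaric acid) | O=C(O)/C=C/c1ccc(O)cc1
A2 | alternative 1 | (1R,2R,5R,6R)-2,6-bis(4-hydroxyphenyl)-3,7-dioxabicyclo[3.3.0]octane-4,8-dione, cis-fused, both aryl groups exo | O=C1[C@@H]2[C@H]([C@@H](O1)c1ccc(O)cc1)C(=O)O[C@H]2c1ccc(O)cc1
A3 | alternative 2 | 1,4-bis[2,4-bis(allyloxy)phenyl]-4-hydroxy-3-{[4-(allyloxy)phenyl](triisopropylsilyloxy)methyl}butan-1-one, stereocentres as at C4, C5 and the carbinol carbon of 14 | O=C(c1ccc(OCC=C)cc1OCC=C)C[C@H]([C@@H](O[Si](C(C)C)(C(C)C)C(C)C)c1ccc(OCC=C)cc1)[C@@H](O)c1ccc(OCC=C)cc1OCC=C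
A4 | alternative 2 | 4-(allyloxy)benzaldehyde | C=CCOc1ccc(C=O)cc1
A5 | alternative 2 | hexa-O-allyl ether and carbinol triisopropylsilyl ether of 14 | O=C(c1ccc(OCC=C)cc1OCC=C)[C@@H]1[C@H]([C@@H](O[Si](C(C)C)(C(C)C)C(C)C)c2ccc(OCC=C)cc2)[C@H](c2ccc(OCC=C)cc2OCC=C)O[C@H]1c1ccc(OCC=C)cc1
A6 | alternative 3 | (5R)-5-[4-(tert-butyldimethylsilyloxy)phenyl]furan-2(5H)-one | O=C1O[C@@H](c2ccc(O[Si](C)(C)C(C)(C)C)cc2)C=C1
A7 | alternative 3 | 1,1-dimethoxy-2-[4-(tert-butyldimethylsilyloxy)phenyl]ethene | COC(OC)=Cc1ccc(O[Si](C)(C)C(C)(C)C)cc1
A8 | alternative 3 | 6,6-dimethoxy-4,7-bis[4-(tert-butyldimethylsilyloxy)phenyl]-3-oxabicyclo[3.2.0]heptan-2-one, cis-fused, aryl groups exo | COC1(OC)[C@@H]2[C@H]([C@@H]1c1ccc(O[Si](C)(C)C(C)(C)C)cc1)C(=O)O[C@H]2c1ccc(O[Si](C)(C)C(C)(C)C)cc1
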